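## Structural features

The target (30) is a cis-fused decalin. Ring A (C1–C5, C10) carries a bromine at C3 and a gem-dimethyl group at C4; ring B (C5–C10) carries an exocyclic methylene (C8=C12) and, at C9, a CH2 link (C11) to a 2,5-dihydroxy-4-formylphenyl ring. β denotes the face of the C10 methyl group. There are four stereocentres, (3S,5S,9R,10R): C3 stands alone beside the quaternary C4, while C5, C10 and C9 are contiguous with the quaternary C10 in the middle; H5, the C10 methyl and the bromine are β, and C11 is α. The fragile groups are the neopentyl secondary bromide (elimination, 1,2-methyl shift), the 1,1-disubstituted alkene (acid-induced migration into the ring and, once the neighbouring phenol is free, closure to a chroman), the hydroquinone (oxidation) and the aryl aldehyde. The real difficulty is the quaternary C10 flanked by two tertiary stereocentres across a cis ring fusion next to a bulky benzylic group, together with a configurationally defined C–Br bond at a neopentyl carbon. The key step reads the C5–C10 bond as the former C=C of a ring A cyclohex-2-enone with its carbonyl at C1, and C6–C7–C8–C9 as a diene, so that ring B and the stereocentres C5, C10 and C9 arise in one cycloaddition, with C8=C12 carried as an allylsilane (C7=C8, C12–Si). The C3 oxygen of the dienophile serves first as the face-directing element and later as the site of the bromine.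

## Logic of the disconnections

30 ⇒ 29. The two phenolic O–H bonds are traced back to O–Si bonds. The free hydroquinone is oxidisable and, beside the C8 methylene, prone to acid-induced ring closure, so it is released last; every earlier step then runs on a capped, electron-poor arene. The forward step must be neither acidic nor oxidative.

29 ⇒ 27. The formyl C=O is traced back to a C≡N bond on the same carbon. A nitrile survives Lewis acid, borohydrides, radicals, acid and phosphonium chemistry and is unmasked in one step. The demand is a partial hydride reduction that leaves the secondary bromide alone.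

27 ⇒ 26. The C3–Br bond is cut and replaced by a C3–O bond of opposite configuration. The bromide is too elimination-prone to be carried, so it enters late by substitution with inversion. The forward step must achieve backside attack at a neopentyl ring carbon.

26 ⇒ 25 ⇒ 24. The C3–H bond is cut (ketone 25) and re-formed on the other face. The cycloaddition can only deliver the C3 oxygen cis to the C10 methyl, whereas invertive bromination needs it trans. Two steps buy the correction; the demand is hydride delivery from the β face.

24 ⇒ 23. The C8=C12 double bond is moved back to C7=C8 with a C12–Si bond, and O3–H back to O–Si. The sensitive methylene becomes a robust allylsilane that the cycloaddition itself produces. The forward step needs protonation at C7 under acid mild enough for the product alkene.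

23 ⇒ 22 ⇒ 20 ⇒ 19. The two C1–H bonds are traced back to the C1=O group. The carbonyl is indispensable as the activating group of the key step but absent from 30. The price is a three-step radical deoxygenation at a hindered carbinol.

19 ⇒ 7 + 18. C5–C6 and C9–C10 are cut. Ring B disappears, three contiguous stereocentres are cleared and the molecule falls into two fragments of similar size. The forward step needs face, endo and regio selectivity on a dienophile that is hindered at both alkene carbons.

18 ⇒ 15 + 16, 15 ⇒ 13. The C8–C12 bond (sp2–sp3 coupling) and then the enol O–S bond are cut. The geometry of the trisubstituted C8=C9 bond is thereby reduced to the geometry of an enolate that can form on one side of the ketone only. The demand is the enolate with oxygen cis to C11.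

13 ⇒ 11 + 12. The aryl–C11 bond is cut. Arylation of an allylic alcohol with migration of the oxidation level gives the ketone directly from two commercial pieces. The demand is that the vinyl ketone survives the conditions that form it.

11 ⇒ 10 ⇒ 9 ⇒ 8. These are protecting-group and oxidation-level changes on the arene: O–Si back to O–H, O–H back to O–CH3, C≡N back to CH=O. They are placed at the outset, where a strong Lewis acid does no harm, so that no oxidative or Lewis acidic demethylation is needed beside the alkene and bromide at the end.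

7 ⇒ 6 ⇒ 4. The O–Si bond and then the C–O bond at the future C3 are cut, the latter traced through a C–B bond to the unsubstituted enone arm of 4. The single stereocentre of fragment 1 is set by catalytic enantioselective conjugate borylation. The demand is addition to the arm without the methyl group and face control beside a quaternary carbon.

4 ⇒ 3 ⇒ 1. The ring C=C bond (dehydrogenation) and the C–CH3 bond (enolate alkylation) are cut. The methyl group is introduced first, at the only enolisable carbon of 1; once the oxygen is in place, enolate methylation would go to the wrong α-carbon.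

## Other disconnections considered

Alternative 1: The cut is C1–C10, with a temporary C3–C8 bond in the precursor. In the forward sense the potassium alkoxide of the bicyclic alcohol A1 undergoes an anionic oxy-Cope shift to the cis-decalin A2, which has the C3 ketone, C4 gem-dimethyl, C10 methyl and a C8=C9 methyl enol ether.
- In its favour: the shift is intramolecular and does not depend on two hindered π systems meeting, which makes it the better of the two plans on kinetic feasibility. The cis fusion is stereospecific, equal to the chosen plan. A2 has no oxygen at C1 and arrives with C3 as a ketone, so the deoxygenation (steps 12–14) and the deprotection and oxidation before the C3 inversion would be saved, a clear advantage. The enol ether is a regiodefined C9 enolate equivalent.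
- Against it: only one skeletal bond and two stereocentres are made. C9, the C9–C11 bond with the whole arene and C12 remain, to be added by alkylation at a neopentyl carbon with a bulky benzylic electrophile and by methylenation of a hindered ketone with an epimerisable neighbour. A1 itself needs an enantioselective cycloaddition, geminal methylation and a face-selective vinyl addition.
- Comparison: the chosen step 11 forms two bonds and three stereocentres and joins the fragments convergently; on step count the two plans would be about equal, with the alternative's uncertainty moved to the C9 alkylation.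

Alternative 2: The cuts are C8–C9 and C7–C8. The cis-hydrindanone A3 is treated with ethyl diazoacetate A4 and a boron Lewis acid; C7 migrates with loss of nitrogen to give the ring-expanded β-keto ester A5.
- In its favour: migration of the less substituted carbon is dependable, and the keto ester differentiates C8 and C9. The bromine is already in place, so no late substitution at C3 beside arene and alkene is needed; on that point the alternative is the better plan, provided A3 is available.
- Against it: the key step creates no stereocentre; all three ring A and fusion stereocentres and the neopentyl bromide must be built into A3 beforehand. The bromide then has to survive the Lewis acid and the later carbanion chemistry at C9 (benzyl addition to a hindered ketone and removal of the resulting hydroxyl with control of C9). The ester carbon must be reduced and eliminated to the methylene.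
- Comparison: the route is linear, the arene enters late, and the stereochemical work is shifted upstream rather than solved. The chosen plan is more convergent and gets more stereochemistry from its key step; the alternative's key step is operationally simpler.

Alternative 3: The cuts are C1–C10 and C4–C5. 2-Methylcyclohex-2-en-1-one A6 and 1-methoxy-3-(trimethylsilyloxy)buta-1,3-diene A7 combine under a chiral oxazaborolidinium Lewis acid, and acid work-up gives the cis-fused enedione A8.
- In its favour: absolute configuration comes from a catalyst acting on two cheap achiral partners, and the diene is far more nucleophilic than 18. On cost of chirality and on rate this alternative is the better plan; the cis fusion is equally secure.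
- Against it: ring A is built, not ring B, so the difficult region is untouched. Still to come would be C4 dimethylation in the presence of a second enolisable ketone, saturation of C1=C2, the same C3 reduction and bromination problem, and the whole C8–C9–C11 array including the C9 stereocentre on a hindered ketone, with the arene attached late and linearly.
- Comparison: the mechanism is the same pericyclic class with equal stereospecificity, but the step count after the key step would be clearly higher than the nine steps that follow 19.

Key step: step 11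

Assumption: the sense of induction of the bisphosphine in step 3 is not predicted here, so the ligand antipode that gives (S)-6 is to be used; the C1 carbinol configuration in 20–22 is left open because step 14 erases it.

## Route

Ar = 4-cyano-2,5-bis(triisopropylsilyloxy)phenyl. Decalin names use the numbering of 30.

Step 1
Reactants: 1 4,4-dimethylcyclohex-2-en-1-one
Product: 3 4,4,6-trimethylcyclohex-2-en-1-one (racemic), via lithium dienolate 2 (not isolated)
Conditions: LiN(i-Pr)2, THF, −78 °C; MeI, −78 → 0 °C
Reagents that add atoms: iodomethane, CI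
Why: Kinetic deprotonation can only occur at C6 (C4 is quaternary), and the cross-conjugated lithium enolate is C-methylated (enolate alkylation); the new stereocentre is erased in step 2.

Step 2
Reactants: 3 4,4,6-trimethylcyclohex-2-en-1-one
Product: 4 2,4,4-trimethylcyclohexa-2,5-dien-1-one
Conditions: DDQ, dioxane, 100 °C
Reagents that add atoms: none
Why: Quinone dehydrogenation of a 4,4-disubstituted cyclohexenone to the cross-conjugated dienone, as in the formation of 1,4-dien-3-ones; the quaternary C4 excludes aromatisation.

Step 3
Reactants: 4 2,4,4-trimethylcyclohexa-2,5-dien-1-one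
Product: 6 (S)-5-hydroxy-2,4,4-trimethylcyclohex-2-en-1-one, via boryl ketone 5 (not isolated)
Conditions: CuCl (3 mol %), Josiphos-type chiral bisphosphine (3 mol %), NaOt-Bu (5 mol %), B2pin2, MeOH, THF, 0 °C; then NaBO3·4H2O, THF/H2O, 0 °C
Reagents that add atoms: bis(pinacolato)diboron (boron of 5), CC1(C)OB(OC1(C)C)B1OC(C)(C)C(C)(C)O1; sodium perborate (oxygen of 6), [Na+].[O-]OB=O
Why: A boryl complex of monovalent copper adds boron to the β-carbon of the unsubstituted, more electrophilic enone arm, with the bisphosphine choosing the alkene face, and MeOH protonates the copper enolate (copper-catalysed enantioselective conjugate borylation of cyclic enones). Oxidation of the C–B bond proceeds with retention and gives the (S)-alcohol; the methyl-bearing arm is left as the dienophile double bond.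

Step 4
Reactants: 6 (S)-5-hydroxy-2,4,4-trimethylcyclohex-2-en-1-one
Product: 7 (S)-5-(tert-butyldimethylsilyloxy)-2,4,4-trimethylcyclohex-2-en-1-one (fragment 1)
Conditions: t-BuMe2SiOTf, 2,6-lutidine, CH2Cl2, −78 °C
Reagents that add atoms: tert-butyldimethylsilyl trifluoromethanesulfonate, CC(C)(C)[Si](C)(C)OS(=O)(=O)C(F)(F)F
Why: The silyl triflate caps the hindered secondary alcohol at low temperature with a base too weak to trigger β-elimination of the hydroxy ketone; the stereocentre is untouched.

Step 5
Reactants: 8 4-bromo-2,5-dimethoxybenzaldehyde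
Product: 9 4-bromo-2,5-dimethoxybenzonitrile
Conditions: I2, 28% aq. NH3, THF, rt
Reagents that add atoms: ammonia, N
Why: The aldimine formed with ammonia is N-iodinated and loses HI (oxidative conversion of an aldehyde into a nitrile); the nitrile is the formyl surrogate that tolerates every later step and deactivates the arene.

Step 6
Reactants: 9 4-bromo-2,5-dimethoxybenzonitrile
Product: 10 4-bromo-2,5-dihydroxybenzonitrile
Conditions: BBr3, CH2Cl2, −78 °C → rt; then H2O
Reagents that add atoms: none
Why: BBr3 cleaves both aryl methyl ethers by bromide attack on the methyl of the boron-complexed ether; nitrile and aryl bromide are inert.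

Step 7
Reactants: 10 4-bromo-2,5-dihydroxybenzonitrile
Product: 11 4-bromo-2,5-bis(triisopropylsilyloxy)benzonitrile
Conditions: i-Pr3SiCl, imidazole, DMF, rt
Reagents that add atoms: chlorotriisopropylsilane, CC(C)[Si](Cl)(C(C)C)C(C)C
Why: Imidazole-mediated silylation of both phenols; the bulky, weakly Lewis basic silyl ethers should tolerate amide bases, organozinc, Me2AlCl, hydrides and mild acid and are removable with fluoride.

Step 8
Reactants: 11 4-bromo-2,5-bis(triisopropylsilyloxy)benzonitrile; 12 penta-1,4-dien-3-ol (excess)
Product: 13 4-(3-oxopent-4-en-1-yl)-2,5-bis(triisopropylsilyloxy)benzonitrile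
Conditions: Pd2(dba)3 (2.5 mol %), [HP(t-Bu)3]BF4 (6 mol %), Cy2NMe, dioxane, 60 °C
Reagents that add atoms: none
Why: Heck arylation of a secondary allylic alcohol: the aryl group adds to a terminal alkene carbon, β-hydride elimination toward the carbinol carbon and tautomerisation give the β-aryl ketone, and the second vinyl group remains as the enone. Excess 12 limits a second arylation.

Step 9
Reactants: 13 4-(3-oxopent-4-en-1-yl)-2,5-bis(triisopropylsilyloxy)benzonitrile
Product: 15 (2Z)-1-Ar-penta-2,4-dien-3-yl trifluoromethanesulfonate, via potassium dienolate 14 (not isolated)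
Conditions: KN(SiMe3)2, THF, −78 °C (ketone added to base); PhNTf2, −78 → 0 °C
Reagents that add atoms: N-phenylbis(trifluoromethanesulfonimide), O=S(=O)(N(c1ccccc1)S(=O)(=O)C(F)(F)F)C(F)(F)F
Why: The ketone can enolise only toward C9; the potassium amide should favour the dienolate with oxygen cis to the arylmethyl group, and O-sulfonylation fixes that geometry (enol triflate formation). Any geometric isomer leads to a diene that cannot reach the s-cis form and is removed by chromatography or stays unreacted in step 11.

Step 10
Reactants: 15 (2Z)-1-Ar-penta-2,4-dien-3-yl trifluoromethanesulfonate; 16 (trimethylsilyl)methylmagnesium chloride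
Product: 18 4-[(2Z)-3-(trimethylsilylmethyl)penta-2,4-dien-1-yl]-2,5-bis(triisopropylsilyloxy)benzonitrile (fragment 2), via (trimethylsilyl)methylzinc chloride 17 (not isolated)
Conditions: 16, ZnCl2, THF, 0 °C; then 15, Pd(PPh3)4 (5 mol %), THF, rt → 40 °C
Reagents that add atoms: none
Why: Transmetalation to zinc gives 17, which couples with the enol triflate at zerovalent palladium with retention of alkene geometry (Negishi coupling), so the silylmethyl group ends cis to the arylmethyl group and the vinyl group trans to it. The organozinc reagent spares the nitrile and has no β-hydrogen.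

Step 11
Reactants: 7 (S)-5-(tert-butyldimethylsilyloxy)-2,4,4-trimethylcyclohex-2-en-1-one; 18 4-[(2Z)-3-(trimethylsilylmethyl)penta-2,4-dien-1-yl]-2,5-bis(triisopropylsilyloxy)benzonitrile
Product: 19 9α-(ArCH2)-3β-(tert-butyldimethylsilyloxy)-4,4,10β-trimethyl-8-(trimethylsilylmethyl)-5βH-decal-7-en-1-one (cis-fused)
Conditions: Me2AlCl (2.2 equiv), CH2Cl2, −78 → −20 °C
Reagents that add atoms: none
Why: Me2AlCl binds the C1 carbonyl of 7 (a second equivalent is taken up by the nitrile of 18), lowers the enone LUMO and scavenges protons that would attack the allylsilane; the reaction is a normal-demand, concerted but asynchronous [4+2] cycloaddition, the closest known type being the Lewis acid-promoted Diels–Alder reaction of 5-substituted 2-methylcyclohex-2-enones with 1-substituted dienes, which gives cis-fused angular-methyl octalones. Ring B closes in the six-membered [4π+2π] mode, suprafacial on both partners, by forming C5–C6 and C9–C10. At C5 and C10, suprafacial addition forces H5 and the C10 methyl cis, and their absolute sense follows from attack anti to the C3 silyloxy group: in the half-chair with that group pseudo-equatorial, the pseudo-axial C4 methyl screens the syn face while the anti face allows chair-like bonding at C5. At C9, the endo transition state places ring A with its complexed C1 carbonyl under the diene, so the outward arylmethyl group ends cis to C1 and trans to the C10 methyl. For regiochemistry, the more advanced bond joins the neopentyl β-carbon C5 to the unsubstituted terminus C6, as the 1-alkyl substituent and above all sterics dictate; the 2-silylmethyl group on its own is a para director that would favour C9–C5 bonding, so this selectivity rests on the steric bias. Face, endo and regio selectivity are therefore needed and are secured by the C3 stereocentre with the C4 gem-dimethyl group, by secondary overlap with the carbonyl, and by the hindrance at C5.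

Step 12
Reactants: 19 9α-(ArCH2)-3β-(tert-butyldimethylsilyloxy)-4,4,10β-trimethyl-8-(trimethylsilylmethyl)-5βH-decal-7-en-1-one
Product: 20 9α-(ArCH2)-3β-(tert-butyldimethylsilyloxy)-4,4,10β-trimethyl-8-(trimethylsilylmethyl)-5βH-decal-7-en-1-ol (C1 epimers)
Conditions: NaBH4, EtOH/THF, 0 °C → rt
Reagents that add atoms: none
Why: Borohydride reduction of the ketone; nitrile, silyl ethers and allylsilane are inert, and the new C1 stereocentre needs no control because step 14 removes it.

Step 13
Reactants: 20 9α-(ArCH2)-3β-(tert-butyldimethylsilyloxy)-4,4,10β-trimethyl-8-(trimethylsilylmethyl)-5βH-decal-7-en-1-ol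
Product: 22 O-[9α-(ArCH2)-3β-(tert-butyldimethylsilyloxy)-4,4,10β-trimethyl-8-(trimethylsilylmethyl)-5βH-decal-7-en-1-yl] S-methyl dithiocarbonate, via sodium xanthate 21 (not isolated)
Conditions: NaN(SiMe3)2, CS2, THF, −78 °C; then MeI, −78 °C → rt
Reagents that add atoms: carbon disulfide, S=C=S; iodomethane, CI
Why: The alkoxide is formed cold and captured at once by CS2, before the C3 silyl group can migrate to O1, and S-methylation gives the xanthate needed for radical deoxygenation.

Step 14
Reactants: 22 O-decalin-1-yl S-methyl dithiocarbonate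
Product: 23 9α-(ArCH2)-3β-(tert-butyldimethylsilyloxy)-4,4,10β-trimethyl-8-(trimethylsilylmethyl)-5βH-decal-7-ene
Conditions: Bu3SnH, AIBN (cat.), toluene, 100 °C
Reagents that add atoms: none
Why: Barton–McCombie deoxygenation: the stannyl radical adds to C=S, β-scission gives the secondary C1 radical, and Bu3SnH transfers hydrogen. The radical has no β-leaving group and only unfavourable 4-exo or 5-endo cyclisations onto C7=C8.

Step 15
Reactants: 23 9α-(ArCH2)-3β-(tert-butyldimethylsilyloxy)-4,4,10β-trimethyl-8-(trimethylsilylmethyl)-5βH-decal-7-ene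
Product: 24 9α-(ArCH2)-4,4,10β-trimethyl-8-methylidene-5βH-decalin-3β-ol
Conditions: TsOH·H2O (0.3 equiv), MeOH/CH2Cl2, 0 °C → rt
Reagents that add atoms: none
Why: The electron-rich allylsilane is protonated at C7 and the β-silyl cation at C8 loses silicon to methanol, placing the double bond at C8=C12 (protodesilylation with allylic transposition). The same medium methanolyses the C3 silyl ether, while the aryl silyl ethers and the far less nucleophilic 1,1-disubstituted alkene should persist.

Step 16
Reactants: 24 9α-(ArCH2)-4,4,10β-trimethyl-8-methylidene-5βH-decalin-3β-ol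
Product: 25 9α-(ArCH2)-4,4,10β-trimethyl-8-methylidene-5βH-decalin-3-one
Conditions: Dess–Martin periodinane, NaHCO3, CH2Cl2, 0 °C → rt
Reagents that add atoms: none
Why: Buffered hypervalent-iodine oxidation of the hindered secondary alcohol; neither α-carbon of the new ketone is a stereocentre, so nothing can epimerise.

Step 17
Reactants: 25 9α-(ArCH2)-4,4,10β-trimethyl-8-methylidene-5βH-decalin-3-one
Product: 26 9α-(ArCH2)-4,4,10β-trimethyl-8-methylidene-5βH-decalin-3α-ol
Conditions: LiBH(s-Bu)3, THF, −78 °C; then H2O
Reagents that add atoms: none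
Why: The bulky hydride attacks C3 from the β face, because the α face is screened by the axial C5–C6 bond of the cis-decalin, and gives the 3α (axial) alcohol: net inversion of the C3 configuration set in step 3.

Step 18
Reactants: 26 9α-(ArCH2)-4,4,10β-trimethyl-8-methylidene-5βH-decalin-3α-ol
Product: 27 9α-(ArCH2)-3β-bromo-4,4,10β-trimethyl-8-methylidene-5βH-decalin
Conditions: PPh3, CBr4, CH2Cl2, 0 → 40 °C
Reagents that add atoms: tetrabromomethane, BrC(Br)(Br)Br
Why: Appel reaction: bromide displaces the alkoxyphosphonium group with inversion (SN2) and gives the 3β (equatorial) bromide with the configuration of 30. Invertive bromination of ring alcohols beside a gem-dimethyl carbon is known but competes with elimination.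

Step 19
Reactants: 27 9α-(ArCH2)-3β-bromo-4,4,10β-trimethyl-8-methylidene-5βH-decalin
Product: 29 4-{[3β-bromo-4,4,10β-trimethyl-8-methylidene-5βH-decalin-9α-yl]methyl}-2,5-bis(triisopropylsilyloxy)benzaldehyde, via N-aluminio aldimine 28 (not isolated)
Conditions: i-Bu2AlH, toluene, −78 → −40 °C; then aq. tartaric acid, 0 °C
Reagents that add atoms: water, O
Why: i-Bu2AlH adds once to the nitrile to give an aluminated aldimine that is stable in the cold, and mild aqueous acid hydrolyses it to the aldehyde; the secondary bromide, the alkene and the aryl silyl ethers should be untouched.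

Step 20
Reactants: 29 4-{[3β-bromo-4,4,10β-trimethyl-8-methylidene-5βH-decalin-9α-yl]methyl}-2,5-bis(triisopropylsilyloxy)benzaldehyde
Product: 30 target
Conditions: Bu4NF, AcOH (1:1), THF, 0 °C, argon
Reagents that add atoms: none
Why: Fluoride cleaves both aryl O–Si bonds; acetic acid buffers the phenoxides so that neither base-induced loss of HBr nor acid-induced alkene migration or chroman closure is invited, and exclusion of air protects the hydroquinone.

## Compound list

1 | 4,4-dimethylcyclohex-2-en-1-one | CC1(C)CCC(=O)C=C1 | starting material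
2 | lithium 4,4-dimethylcyclohexa-1,5-dien-1-olate | [Li+].[O-]C1=CCC(C)(C)C=C1 | intermediate
3 | 4,4,6-trimethylcyclohex-2-en-1-one (racemic) | CC1CC(C)(C)C=CC1=O | intermediate
4 | 2,4,4-trimethylcyclohexa-2,5-dien-1-one | CC1=CC(C)(C)C=CC1=O | intermediate
5 | (S)-2,4,4-trimethyl-5-(4,4,5,5-tetramethyl-1,3,2-dioxaborolan-2-yl)cyclohex-2-en-1-one | CC1=CC(C)(C)[C@@H](B2OC(C)(C)C(C)(C)O2)CC1=O | intermediate
6 | (S)-5-hydroxy-2,4,4-trimethylcyclohex-2-en-1-one | CC1=CC(C)(C)[C@@H](O)CC1=O | intermediate
7 | (S)-5-(tert-butyldimethylsilyloxy)-2,4,4-trimethylcyclohex-2-en-1-one (fragment 1) | CC1=CC(C)(C)[C@@H](O[Si](C)(C)C(C)(C)C)CC1=O | intermediate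
8 | 4-bromo-2,5-dimethoxybenzaldehyde | COc1cc(Br)c(OC)cc1C=O | starting material
9 | 4-bromo-2,5-dimethoxybenzonitrile | N#Cc1cc(OC)c(Br)cc1OC | intermediate
10 | 4-bromo-2,5-dihydroxybenzonitrile | N#Cc1cc(O)c(Br)cc1O | intermediate
11 | 4-bromo-2,5-bis(triisopropylsilyloxy)benzonitrile | N#Cc1cc(O[Si](C(C)C)(C(C)C)C(C)C)c(Br)cc1O[Si](C(C)C)(C(C)C)C(C)C | intermediate
12 | penta-1,4-dien-3-ol | C=CC(O)C=C | starting material
13 | 4-(3-oxopent-4-en-1-yl)-2,5-bis(triisopropylsilyloxy)benzonitrile | C=CC(=O)CCc1cc(O[Si](C(C)C)(C(C)C)C(C)C)c(C#N)cc1O[Si](C(C)C)(C(C)C)C(C)C | intermediate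
14 | potassium (2Z)-1-[4-cyano-2,5-bis(triisopropylsilyloxy)phenyl]penta-2,4-dien-3-olate | [K+].C=C/C([O-])=C/Cc1cc(O[Si](C(C)C)(C(C)C)C(C)C)c(C#N)cc1O[Si](C(C)C)(C(C)C)C(C)C | intermediate
15 | (2Z)-1-[4-cyano-2,5-bis(triisopropylsilyloxy)phenyl]penta-2,4-dien-3-yl trifluoromethanesulfonate | C=C/C(OS(=O)(=O)C(F)(F)F)=C/Cc1cc(O[Si](C(C)C)(C(C)C)C(C)C)c(C#N)cc1O[Si](C(C)C)(C(C)C)C(C)C | intermediate
16 | (trimethylsilyl)methylmagnesium chloride | C[Si](C)(C)C[Mg]Cl | starting material
17 | (trimethylsilyl)methylzinc chloride | C[Si](C)(C)C[Zn]Cl | intermediate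
18 | 4-[(2Z)-3-(trimethylsilylmethyl)penta-2,4-dien-1-yl]-2,5-bis(triisopropylsilyloxy)benzonitrile (fragment 2; arylmethyl trans to vinyl) | C=C/C(C[Si](C)(C)C)=C/Cc1cc(O[Si](C(C)C)(C(C)C)C(C)C)c(C#N)cc1O[Si](C(C)C)(C(C)C)C(C)C | intermediate
19 | cis-fused adduct: 1-oxo, 3β-OSi(t-Bu)Me2, 4,4,10β-trimethyl, 5β-H, C7=C8, 8-CH2SiMe3, 9α-CH2Ar | C[Si](C)(C)CC1=CC[C@@H]2C(C)(C)[C@@H](O[Si](C)(C)C(C)(C)C)CC(=O)[C@]2(C)[C@@H]1Cc1cc(O[Si](C(C)C)(C(C)C)C(C)C)c(C#N)cc1O[Si](C(C)C)(C(C)C)C(C)C | intermediate
20 | C1 alcohol of 19 (C1 epimers) | C[Si](C)(C)CC1=CC[C@@H]2C(C)(C)[C@@H](O[Si](C)(C)C(C)(C)C)CC(O)[C@]2(C)[C@@H]1Cc1cc(O[Si](C(C)C)(C(C)C)C(C)C)c(C#N)cc1O[Si](C(C)C)(C(C)C)C(C)C | intermediate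
21 | sodium O-alkyl dithiocarbonate of 20 | [Na+].C[Si](C)(C)CC1=CC[C@@H]2C(C)(C)[C@@H](O[Si](C)(C)C(C)(C)C)CC(OC(=S)[S-])[C@]2(C)[C@@H]1Cc1cc(O[Si](C(C)C)(C(C)C)C(C)C)c(C#N)cc1O[Si](C(C)C)(C(C)C)C(C)C | intermediate
22 | O-alkyl S-methyl dithiocarbonate of 20 | C[Si](C)(C)CC1=CC[C@@H]2C(C)(C)[C@@H](O[Si](C)(C)C(C)(C)C)CC(OC(=S)SC)[C@]2(C)[C@@H]1Cc1cc(O[Si](C(C)C)(C(C)C)C(C)C)c(C#N)cc1O[Si](C(C)C)(C(C)C)C(C)C | intermediate
23 | C1-deoxygenated allylsilane: 3β-OSi(t-Bu)Me2, 4,4,10β-trimethyl, 5β-H, C7=C8, 8-CH2SiMe3, 9α-CH2Ar | C[Si](C)(C)CC1=CC[C@@H]2C(C)(C)[C@@H](O[Si](C)(C)C(C)(C)C)CC[C@]2(C)[C@@H]1Cc1cc(O[Si](C(C)C)(C(C)C)C(C)C)c(C#N)cc1O[Si](C(C)C)(C(C)C)C(C)C | intermediate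
24 | 9α-(ArCH2)-4,4,10β-trimethyl-8-methylidene-5βH-decalin-3β-ol | C=C1CC[C@@H]2C(C)(C)[C@@H](O)CC[C@]2(C)[C@@H]1Cc1cc(O[Si](C(C)C)(C(C)C)C(C)C)c(C#N)cc1O[Si](C(C)C)(C(C)C)C(C)C | intermediate
25 | 9α-(ArCH2)-4,4,10β-trimethyl-8-methylidene-5βH-decalin-3-one | C=C1CC[C@@H]2C(C)(C)C(=O)CC[C@]2(C)[C@@H]1Cc1cc(O[Si](C(C)C)(C(C)C)C(C)C)c(C#N)cc1O[Si](C(C)C)(C(C)C)C(C)C | intermediate
26 | 9α-(ArCH2)-4,4,10β-trimethyl-8-methylidene-5βH-decalin-3α-ol | C=C1CC[C@@H]2C(C)(C)[C@H](O)CC[C@]2(C)[C@@H]1Cc1cc(O[Si](C(C)C)(C(C)C)C(C)C)c(C#N)cc1O[Si](C(C)C)(C(C)C)C(C)C | intermediate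
27 | 9α-(ArCH2)-3β-bromo-4,4,10β-trimethyl-8-methylidene-5βH-decalin | C=C1CC[C@@H]2C(C)(C)[C@@H](Br)CC[C@]2(C)[C@@H]1Cc1cc(O[Si](C(C)C)(C(C)C)C(C)C)c(C#N)cc1O[Si](C(C)C)(C(C)C)C(C)C | intermediate
28 | N-(diisobutylalumanyl) aldimine from 27 | C=C1CC[C@@H]2C(C)(C)[C@@H](Br)CC[C@]2(C)[C@@H]1Cc1cc(O[Si](C(C)C)(C(C)C)C(C)C)c(C=N[Al](CC(C)C)CC(C)C)cc1O[Si](C(C)C)(C(C)C)C(C)C | intermediate
29 | 4-{[3β-bromo-4,4,10β-trimethyl-8-methylidene-5βH-decalin-9α-yl]methyl}-2,5-bis(triisopropylsilyloxy)benzaldehyde | C=C1CC[C@@H]2C(C)(C)[C@@H](Br)CC[C@]2(C)[C@@H]1Cc1cc(O[Si](C(C)C)(C(C)C)C(C)C)c(C=O)cc1O[Si](C(C)C)(C(C)C)C(C)C | intermediate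
30 | 4-{[(1R,4aS,6S,8aR)-6-bromo-5,5,8a-trimethyl-2-methylidenedecahydronaphthalen-1-yl]methyl}-2,5-dihydroxybenzaldehyde | C=C1CC[C@@H]2C(C)(C)[C@@H](Br)CC[C@]2(C)[C@@H]1Cc1cc(O)c(C=O)cc1O | target

## Step count and least certain steps

Total: 20 steps (fragment 1 in steps 1–4, fragment 2 in steps 5–10, union in step 11, nine steps after it). Longest linear sequence: 16 steps (8 → 30 through steps 5–11 and 12–20).

**Step 11 (key step).** Bond formation may run through the silicon-activated terminus C9, either as open-chain conjugate allylation of the enone at C5 with loss of silicon or as cycloaddition with reversed orientation. If the congested cycloaddition is slow, the β-silyloxy group may also be lost from the Lewis acid-bound ketone. The fallback removes silicon from the diene; it sets out from 15 (with 7) and returns at 24.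
- Stille coupling of 15 with Bu3SnCH2OH (Pd(PPh3)4, LiCl, dioxane) would give the hydroxymethyl diene F1, which is silylated (t-BuMe2SiCl, imidazole) to the silyloxymethyl diene F2.
- F2 has no para-directing silylmethyl group and no allylsilane; with 7 under Me2AlCl, supported by high pressure if needed because this diene is less electron-rich, it would give the C12-silyloxy adduct F3.
- The conditions of steps 12–14 would take F3 to the C1 alcohol F4, the xanthate F5 and the deoxygenated bis-silyl ether F6.
- Acid methanolysis of both alkyl silyl ethers gives the diol F7. Reductive 1,3-transposition of its primary allylic alcohol through the allylic diazene (2-nitrobenzenesulfonylhydrazide, PPh3, diethyl azodicarboxylate; the hindered C3 hydroxyl does not react) moves the double bond to C8=C12 and gives 24.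

**Step 18.** Elimination of the activated axial oxygen toward C2, or a 1,2-shift of the C4 methyl, may outrun the slow backside attack at the neopentyl carbon. The fallback separates activation from substitution: 26 is converted with ClCH2SO2Cl and pyridine into the 3α-chloromethanesulfonate F8, a leaving group suited to hindered secondary centres, and F8 is displaced by LiBr in a dipolar aprotic solvent at the lowest workable temperature to return at 27.

**Step 3.** Enantioface discrimination at a β-carbon flanked by a quaternary centre may be insufficient, and over-borylation or β-elimination of the hydroxy ketone during oxidative work-up may erode the material. The fallback starts from 4: borylation with CuCl and an achiral bisphosphine gives the racemic boryl ketone F9 (not isolated), which is oxidised to the racemic alcohol F10. Kinetic resolution by lipase-catalysed acetylation (Candida antarctica lipase B, vinyl acetate) should convert the (R)-enantiomer into the (R)-acetate F11 and leave (S)-6, at which the route is rejoined.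

**Step 8.** The vinyl ketone may undergo a second arylation or polymerise as it forms, and the silyl ether ortho to the nitrile may be cleaved by base. The fallback builds the enone in stages from 11: Heck reaction with allyl alcohol (Pd(OAc)2, Bu4NCl, NaHCO3, DMF) gives the 3-arylpropanal F12, vinylmagnesium bromide at −78 °C adds to the aldehyde in preference to the nitrile to give the allylic alcohol F13, and oxidation (Dess–Martin periodinane) returns at 13.

**Step 15.** The new exocyclic double bond may migrate into the ring during the prolonged acid exposure that the hindered neopentyl silyl ether needs. The fallback decouples the two events, starting from 23: brief treatment with a catalytic sulfonic acid in wet MeCN at 0 °C effects only the fast protodesilylation and gives the exocyclic alkene silyl ether F14; buffered HF·pyridine in THF then removes the alkyl silyl group without a strong protic acid and returns at 24.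

## Further compounds

F1 | step 11 | 4-[(2Z)-3-(hydroxymethyl)penta-2,4-dien-1-yl]-2,5-bis(triisopropylsilyloxy)benzonitrile | C=C/C(CO)=C/Cc1cc(O[Si](C(C)C)(C(C)C)C(C)C)c(C#N)cc1O[Si](C(C)C)(C(C)C)C(C)C
F2 | step 11 | 4-[(2Z)-3-(tert-butyldimethylsilyloxymethyl)penta-2,4-dien-1-yl]-2,5-bis(triisopropylsilyloxy)benzonitrile | C=C/C(CO[Si](C)(C)C(C)(C)C)=C/Cc1cc(O[Si](C(C)C)(C(C)C)C(C)C)c(C#N)cc1O[Si](C(C)C)(C(C)C)C(C)C
F3 | step 11 | cis-fused adduct as 19 with 8-CH2OSi(t-Bu)Me2 in place of 8-CH2SiMe3 | CC(C)(C)[Si](C)(C)OCC1=CC[C@@H]2C(C)(C)[C@@H](O[Si](C)(C)C(C)(C)C)CC(=O)[C@]2(C)[C@@H]1Cc1cc(O[Si](C(C)C)(C(C)C)C(C)C)c(C#N)cc1O[Si](C(C)C)(C(C)C)C(C)C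
F4 | step 11 | C1 alcohol of F3 (C1 epimers) | CC(C)(C)[Si](C)(C)OCC1=CC[C@@H]2C(C)(C)[C@@H](O[Si](C)(C)C(C)(C)C)CC(O)[C@]2(C)[C@@H]1Cc1cc(O[Si](C(C)C)(C(C)C)C(C)C)c(C#N)cc1O[Si](C(C)C)(C(C)C)C(C)C
F5 | step 11 | O-alkyl S-methyl dithiocarbonate of F4 | CC(C)(C)[Si](C)(C)OCC1=CC[C@@H]2C(C)(C)[C@@H](O[Si](C)(C)C(C)(C)C)CC(OC(=S)SC)[C@]2(C)[C@@H]1Cc1cc(O[Si](C(C)C)(C(C)C)C(C)C)c(C#N)cc1O[Si](C(C)C)(C(C)C)C(C)C
F6 | step 11 | C1-deoxygenated bis(tert-butyldimethylsilyl) ether (3β-O and C12-O) | CC(C)(C)[Si](C)(C)OCC1=CC[C@@H]2C(C)(C)[C@@H](O[Si](C)(C)C(C)(C)C)CC[C@]2(C)[C@@H]1Cc1cc(O[Si](C(C)C)(C(C)C)C(C)C)c(C#N)cc1O[Si](C(C)C)(C(C)C)C(C)C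
F7 | step 11 | 9α-(ArCH2)-8-(hydroxymethyl)-4,4,10β-trimethyl-5βH-decal-7-en-3β-ol | OCC1=CC[C@@H]2C(C)(C)[C@@H](O)CC[C@]2(C)[C@@H]1Cc1cc(O[Si](C(C)C)(C(C)C)C(C)C)c(C#N)cc1O[Si](C(C)C)(C(C)C)C(C)C
F8 | step 18 | 3α-chloromethanesulfonate of 26 | C=C1CC[C@@H]2C(C)(C)[C@H](OS(=O)(=O)CCl)CC[C@]2(C)[C@@H]1Cc1cc(O[Si](C(C)C)(C(C)C)C(C)C)c(C#N)cc1O[Si](C(C)C)(C(C)C)C(C)C
F9 | step 3 | racemic 2,4,4-trimethyl-5-(4,4,5,5-tetramethyl-1,3,2-dioxaborolan-2-yl)cyclohex-2-en-1-one | CC1=CC(C)(C)C(B2OC(C)(C)C(C)(C)O2)CC1=O
F10 | step 3 | racemic 5-hydroxy-2,4,4-trimethylcyclohex-2-en-1-one | CC1=CC(C)(C)C(O)CC1=O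
F11 | step 3 | (R)-5-acetoxy-2,4,4-trimethylcyclohex-2-en-1-one | CC1=CC(C)(C)[C@H](OC(C)=O)CC1=O
F12 | step 8 | 4-(3-oxopropyl)-2,5-bis(triisopropylsilyloxy)benzonitrile | O=CCCc1cc(O[Si](C(C)C)(C(C)C)C(C)C)c(C#N)cc1O[Si](C(C)C)(C(C)C)C(C)C
F13 | step 8 | 4-(3-hydroxypent-4-en-1-yl)-2,5-bis(triisopropylsilyloxy)benzonitrile (racemic) | C=CC(O)CCc1cc(O[Si](C(C)C)(C(C)C)C(C)C)c(C#N)cc1O[Si](C(C)C)(C(C)C)C(C)C
F14 | step 15 | 9α-(ArCH2)-3β-(tert-butyldimethylsilyloxy)-4,4,10β-trimethyl-8-methylidene-5βH-decalin | C=C1CC[C@@H]2C(C)(C)[C@@H](O[Si](C)(C)C(C)(C)C)CC[C@]2(C)[C@@H]1Cc1cc(O[Si](C(C)C)(C(C)C)C(C)C)c(C#N)cc1O[Si](C(C)C)(C(C)C)C(C)C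
A1 | alternative 1 | 1-methoxy-3,3,5-trimethyl-2-vinylbicyclo[2.2.2]oct-5-en-2-ol, vinyl syn to the C5=C6 bridge | CO[C@@]12CC[C@@H](C(C)=C1)C(C)(C)[C@@]2(O)C=C
A2 | alternative 1 | cis-fused 8-methoxy-4,4,10-trimethyldecal-8-en-3-one (target numbering) | COC=1CC[C@@H]2C(C)(C)C(=O)CC[C@]2(C)C=1
A3 | alternative 2 | cis-fused 5-bromo-4,4,7a-trimethyloctahydro-1H-inden-1-one, bromine cis to the angular methyl | C1C[C@@H]2C(C)(C)[C@@H](Br)CC[C@]2(C)C1=O
A4 | alternative 2 | ethyl diazoacetate | CCOC(=O)C=[N+]=[N-]
A5 | alternative 2 | cis-fused ethyl 3-bromo-4,4,10-trimethyl-9-oxodecalin-8-carboxylate (target numbering, C8 unspecified) | CCOC(=O)C1CC[C@@H]2C(C)(C)[C@@H](Br)CC[C@]2(C)C1=O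
A6 | alternative 3 | 2-methylcyclohex-2-en-1-one | CC1=CCCCC1=O
A7 | alternative 3 | (E)-1-methoxy-3-(trimethylsilyloxy)buta-1,3-diene | CO/C=C/C(=C)O[Si](C)(C)C
A8 | alternative 3 | cis-fused 10-methyloctal-1-ene-3,9-dione (target numbering) | O=C1CCC[C@@H]2CC(=O)C=C[C@]12C
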